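## Analysis of the target

Target 23 is a dihydroflavonol 3-O-methyl ether: a chroman-4-one in which benzo ring A is fused to pyranone ring C, with ring B attached at C2. Ring A carries 5-OH, 6-OH and 7-OMe and is free only at C8; ring B is a 2,3-dihydroxy-4-methoxyphenyl group; C3 carries the only aliphatic methyl ether. The stereocentres C2 (R) and C3 (R) are adjacent, with aryl and methoxy trans, both equatorial on the half-chair of ring C and H2 and H3 anti. C3 is alpha to the C4 ketone and C2 is a benzylic carbon beta to it through O1, so base or strong acid can scramble the pair by enolisation or by retro-oxa-Michael opening to the chalcone, dehydrogenation to the flavonol is a constant sink, and the catechol of ring A and the pyrogallol monomethyl ether of ring B are oxidised by air. The difficulty is to set this labile trans pair in the absolute sense while telling apart seven oxygen atoms of four kinds (four free phenols, two aryl methyl ethers, one alkyl methyl ether, one ketone). The route rests on the atoms O1–C8a–C4a–C4, which with ring A form the oxadiene of an ortho-quinone methide, C2=C3 being the matching two-carbon partner. Ring B polarises that alkene so that oxygen goes to C2, but an oxygen on C3 would overrule it, so C3 must enter with a substituent that is not a π-donor and is later exchanged for oxygen with retention: boron.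

## Retrosynthetic reasoning

**Phenol protection (23 ⇒ 22 ⇒ 20).** The four phenols are masked in two classes. The 6-, 2'- and 3'-oxygens are benzyl ethers in 22 and fall together in a final hydrogenolysis. The 5-oxygen is a methyl ether in 20, because it is the one aryl methyl ether that sits peri to the C4 carbonyl and can be cleaved by chelation while the 7- and 4'-methoxy groups stay. This lets both aromatic rings be taken from simple precursors with the oxygen pattern already complete.

**Oxidation level at C4 (20 ⇒ 19 ⇒ 18).** The ketone is traced back to the benzylic alcohol 19 and this to the benzylic methyl ether 18. As long as C4 is sp3, C3 cannot enolise and ring C cannot open, so the stereocentres are safe during all basic and acidic steps. The C4 methoxy group is also exactly what the ring-forming step leaves behind.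

**Oxygen at C3 (18 ⇒ 17 ⇒ 15).** The C3–O bond is cut back to a C3–B bond. Forward, the boronate of 15 is oxidised with retention to alcohol 17, which is methylated while the molecule is still base-stable. This turns C3 into a carbon that, at the alkene stage, carried no donor.

**Ring C (15 ⇒ 6 + 11 + 12).** The O1–C2 and C3–C4 bonds are cut. No other pair of cuts divides the molecule into two aromatic halves of similar size and leaves O1, C8a, C4a and C4 all inside one simple ring A building block, salicylaldehyde 6. C2 and C3 come from (E)-styrylboronate 11, and the C4 methoxy group from orthoformate 12. The forward reaction has to place oxygen at C2, transfer the E geometry into the 2,3-trans relationship, and select one face of the alkene.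

**Ring A piece (6 ⇒ 4 ⇒ 2 ⇒ 1).** The formyl carbon is removed from 6 to give phenol 4, whose hydroxyl is traced to the formyl group of aldehyde 2, the benzyl ether of syringaldehyde 1. Phenol 4 is symmetric with the para position blocked, so the formylation has only one possible outcome. The hydroxyl of 1, the oxygen that must end free at C6, is marked as a benzyl ether from the first step.

**Ring B piece (11 ⇒ 8 + 9; 8 ⇒ 7).** The alkene of 11 is cut to aldehyde 8 and the one-carbon diboron reagent 9, a single olefination that gives the E isomer. Aldehyde 8 is the bis-benzyl ether of commercial 7, which already has the full ring B oxygen pattern.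

## Alternatives that were turned down

**Alternative 1:** Ring C is closed at C3–C4 by a radical–acyl coupling.
- Disconnection: C3–C4. The precursor is seco acid A1, in which the O1–C2 aryl ether is already present, ring A carries a thioester where C4 will be, and C3 is a carboxylic acid carbon bearing the methoxy group.
- Forward key step: under dual catalysis (for example Ir[dF(CF3)ppy]2(dtbbpy)PF6 with NiCl2(dme) and a bipyridine), photoredox decarboxylation gives the alpha-methoxy C3 radical. Zerovalent nickel inserts into the thioester C–S bond, the acylnickel captures the radical, and reductive elimination gives ketone A2, which is identical with 20.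
- For: C4 arrives as the ketone and C3 already carries its methoxy group, so only two steps remain. C2 could be set by conventional asymmetric oxidation of a cinnamate. On both points it is stronger than the chosen route, which needs six steps after its key step and depends on an untested catalyst-controlled cycloaddition.
- Against: C3 passes through a planar radical, so its configuration depends only on substrate control from C2 during ring closure. The radical is beta to an aryloxy group and can fragment. The acylnickel is flanked by two ortho substituents and may lose CO. A1 requires an aryl ether between a hindered, electron-poor phenol and a secondary benzylic carbon that ring B makes prone to ionisation, so clean inversion is doubtful, and A1 is estimated at eight or more linear steps.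
- Comparison: the chosen route offers in return two fragments made in three and two steps, and a relative configuration fixed by the mechanism rather than by a ring-closing preference.

**Alternative 2:** The C2 hydroxyl is captured by a ring A ortho-quinone.
- Disconnection: O1–C8a. The precursor is hydroxy ketone A3, whose two aryl groups are the same 2,3-dihydroxy-4-methoxyphenyl unit, free in ring A and benzylated in ring B.
- Forward key step: oxidation of the ring A catechol to the 5,6-ortho-quinone makes C8a the beta carbon of an enone. The C2 hydroxyl adds there in a six-membered conjugate addition, and tautomerisation restores the catechol, giving A4.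
- For: one hydrogenolysis from A4 gives 23, ring A needs no protecting groups, and both rings come from the substitution pattern of 7. In protecting-group economy and in steps after the key step it is stronger than the chosen route.
- Against: the stereochemical problem is moved into an anti-selective asymmetric aldol of an alpha-methoxy aryl ketone, for which this pattern offers no reliable handle. A3 is prone to retro-aldol cleavage and dehydration. A4 has one more oxygen on ring A than A3, so it is more easily oxidised than its precursor and over-oxidation towards the quinone and the flavonol is built into the step.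
- Comparison: the chosen route sets both stereocentres in the same event that makes the C–C and C–O bonds, and its intermediates are at no point more oxidisable than their precursors.

**Alternative 3:** Ring A is built last by a Diels–Alder benzannulation.
- Disconnection: C4a–C5 and C8–C8a. A preformed ring C, bromo-dihydropyranone A5 carrying the C2 aryl and C3 methoxy groups, is the dienophile, and silyl ketene acetal diene A6 supplies C5–C8 with the 6-benzyloxy and 7-methoxy groups.
- Forward key step: cycloaddition joins the CH2 terminus of A6 to C8a and the ketene acetal carbon to C4a. Loss of Me3SiOMe and HBr followed by enolisation aromatises ring A and gives A7, identical with 22.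
- For: the diene polarity fixes the ring A pattern, the 5-hydroxyl arrives free, C2 and C3 could come from a known type of catalytic asymmetric hetero-Diels–Alder reaction of aldehyde 8, and A7 is one step from 23. On these points it is stronger than the chosen route.
- Against: A5 is a vinylogous ester and therefore an electron-rich, poor dienophile. A6 is a tetra-oxygenated diene whose disubstituted terminus disfavours the s-cis conformer, and it is easily hydrolysed. The heat needed endangers C3 (alpha to the ketone) and invites retro-oxa-Michael opening. A Mukaiyama–Michael addition without ring closure is a likely detour, and building A5 and A6 is estimated at seven or more steps.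
- Comparison: the chosen route takes the six carbons and three oxygens of ring A from syringaldehyde instead of assembling them, and exposes no epimerisable ketone to heat.

Key step: step 6

Assumption: the sense of induction of the chiral acid in step 6 cannot be derived from structure alone. The acid is used as the enantiomer that delivers the drawn configuration of 15.

## Route

Step 1
Reactants: 1 syringaldehyde
Product: 2 4-(benzyloxy)-3,5-dimethoxybenzaldehyde
Conditions: BnBr, K2CO3, DMF, 60 °C
Reagents that add atoms: benzyl bromide, BrCc1ccccc1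
Why: Williamson etherification of the only phenol. The benzyl ether marks the oxygen that ends as the free 6-OH and prevents the next step from giving a hydroquinone.

Step 2
Reactants: 2 4-(benzyloxy)-3,5-dimethoxybenzaldehyde
Product: 4 4-(benzyloxy)-3,5-dimethoxyphenol, via aryl formate 3 (not isolated)
Conditions: mCPBA, CH2Cl2, 0 °C → rt; aq. NaHCO3 wash; then K2CO3 (cat.), MeOH, rt
Reagents that add atoms: 3-chloroperoxybenzoic acid (mCPBA), OOC(=O)c1cccc(Cl)c1
Why: Baeyer–Villiger (Dakin-type) oxidation; the electron-rich aryl group migrates in the Criegee intermediate to give formate 3, which mild methanolysis cleaves to the phenol.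

Step 3
Reactants: 4 4-(benzyloxy)-3,5-dimethoxyphenol
Product: 6 3-(benzyloxy)-6-hydroxy-2,4-dimethoxybenzaldehyde, via salicyl alcohol 5 (not isolated)
Conditions: MgCl2, Et3N, (CH2O)n, MeCN, reflux
Reagents that add atoms: formaldehyde (as paraformaldehyde), C=O
Why: Casnati–Skattebøl ortho-formylation; the magnesium phenoxide directs formaldehyde to the ortho carbon to give 5, which a second formaldehyde oxidises by hydride transfer. The two ortho positions are equivalent and the para position is blocked, so only one aldehyde can form.

Step 4
Reactants: 7 2,3-dihydroxy-4-methoxybenzaldehyde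
Product: 8 2,3-bis(benzyloxy)-4-methoxybenzaldehyde
Conditions: BnBr, K2CO3, DMF, 60 °C
Reagents that add atoms: benzyl bromide, BrCc1ccccc1
Why: Double Williamson etherification. Benzyl is chosen so that all three protecting groups fall in the last step and the 2-benzyloxy group can act as a donor in step 6.

Step 5
Reactants: 8 2,3-bis(benzyloxy)-4-methoxybenzaldehyde; 9 bis[(pinacolato)boryl]methane
Product: 11 (E)-2-{2-[2,3-bis(benzyloxy)-4-methoxyphenyl]ethenyl}-4,4,5,5-tetramethyl-1,3,2-dioxaborolane, via lithium alkoxide adduct 10 (not isolated)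
Conditions: 2,2,6,6-tetramethylpiperidine, n-BuLi, THF, 0 °C; 9, 0 °C; then 8, −78 °C → rt
Reagents that add atoms: none
Why: Boron–Wittig olefination; deprotonated 9 adds to the aldehyde to give 10, which loses a boron–oxygen fragment by syn elimination. The elimination through the less crowded arrangement should give the E alkene.

Step 6
Reactants: 6 3-(benzyloxy)-6-hydroxy-2,4-dimethoxybenzaldehyde; 11 (E)-2-{2-[2,3-bis(benzyloxy)-4-methoxyphenyl]ethenyl}-4,4,5,5-tetramethyl-1,3,2-dioxaborolane; 12 trimethyl orthoformate
Product: 15 (2S,3S)-6-(benzyloxy)-2-[2,3-bis(benzyloxy)-4-methoxyphenyl]-4,5,7-trimethoxy-3-(4,4,5,5-tetramethyl-1,3,2-dioxaborolan-2-yl)chromane (2,3-trans; both C4 epimers), via dimethyl acetal 13 (not isolated), via ortho-quinone methide 14 (not isolated)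
Conditions: 3,3'-bis(2,4,6-triisopropylphenyl)-1,1'-binaphthyl-2,2'-diyl hydrogen phosphate [TRIP] (10 mol %, the appropriate enantiomer), 5 Å MS, toluene, −20 → 0 °C
Reagents that add atoms: trimethyl orthoformate, COC(OC)OC
Why: Proposed new method: the acid converts 6 and 12 into acetal 13, which loses methanol to the 4-methoxy ortho-quinone methide 14, reacting as its O-protonated form (an O-methyl oxocarbenium ion hydrogen-bonded and ion-paired to the chiral phosphate); the boron-bearing carbon of 11 (future C3) attacks C4 and the phenol oxygen closes onto the developing C2 cation in an asynchronous inverse-demand [4+2] that forms C3–C4 and O1–C2. The closest known reaction types are the chiral Brønsted acid-catalysed hetero-Diels–Alder reaction of in situ ortho-quinone methides with styrenes and the acid-mediated union of salicylaldehydes, orthoformates and styrenes to 4-alkoxy-2-arylchromans; an alkenylboronate has not been shown as the two-carbon partner. Ring C closes by cycloaddition, suprafacial on both partners (in the stepwise limit a 6-exo-trig capture of the para-quinone-methide-like C2 cation by the phenol oxygen). Orientation: the boronate is not a π-donor, so the 4-methoxy and 2-benzyloxy groups of ring B alone decide that the cation develops at C2 and oxygen bonds there. Relative configuration: the E geometry of 11 is carried into the 2,3-trans arrangement. Absolute configuration: the phosphate held by the phenolic OH must fix both the open face of the oxadiene and the endo or exo approach, because it is the alkene face, not C4, that defines C2 and C3; C4 itself may be a mixture since it becomes the ketone. The adduct must also survive, so sieves, a non-nucleophilic solvent and low temperature are used to keep the C4 ether from re-ionising next to boron.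

Step 7
Reactants: 15 (2S,3S)-6-(benzyloxy)-2-[2,3-bis(benzyloxy)-4-methoxyphenyl]-4,5,7-trimethoxy-3-(4,4,5,5-tetramethyl-1,3,2-dioxaborolan-2-yl)chromane
Product: 17 (2R,3S)-6-(benzyloxy)-2-[2,3-bis(benzyloxy)-4-methoxyphenyl]-4,5,7-trimethoxychroman-3-ol (both C4 epimers), via borate ester 16 (not isolated)
Conditions: NaBO3·4H2O, THF/H2O (1:1), rt
Reagents that add atoms: sodium perborate, written as its dimeric salt Na2[B2(O2)2(OH)4], [Na+].[Na+].O[B-]1(O)OO[B-](O)(O)OO1
Why: Oxidation of a secondary alkylboronate; the peroxide adds to boron and C3 migrates from boron to oxygen with retention to give 16, which hydrolyses in the flask. Near-neutral perborate should let this migration outrun beta-alkoxy elimination and leaves the acid-labile C4 ether alone; the descriptors change only because oxygen replaces boron.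

Step 8
Reactants: 17 (2R,3S)-6-(benzyloxy)-2-[2,3-bis(benzyloxy)-4-methoxyphenyl]-4,5,7-trimethoxychroman-3-ol
Product: 18 (2R,3S)-6-(benzyloxy)-2-[2,3-bis(benzyloxy)-4-methoxyphenyl]-3,4,5,7-tetramethoxychromane (both C4 epimers)
Conditions: NaH, MeI, THF/DMF, 0 °C → rt
Reagents that add atoms: iodomethane, CI
Why: Williamson O-methylation of the secondary alkoxide. At this oxidation level C3 has no acidic hydrogen and ring C cannot open, so the stereocentres are safe under base.

Step 9
Reactants: 18 (2R,3S)-6-(benzyloxy)-2-[2,3-bis(benzyloxy)-4-methoxyphenyl]-3,4,5,7-tetramethoxychromane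
Product: 19 (2R,3S)-6-(benzyloxy)-2-[2,3-bis(benzyloxy)-4-methoxyphenyl]-3,5,7-trimethoxychroman-4-ol (both C4 epimers)
Conditions: p-TsOH·H2O (10 mol %), THF/H2O (4:1), rt
Reagents that add atoms: water, O
Why: SN1 solvolysis of a benzylic ether; the C4 cation is stabilised by O1 and by the 5- and 7-methoxy groups, so dilute acid in wet THF exchanges methoxy for hydroxyl. Boron is already gone, so the cation has no beta-elimination path through it, and the C4 epimer mixture does not matter.

Step 10
Reactants: 19 (2R,3S)-6-(benzyloxy)-2-[2,3-bis(benzyloxy)-4-methoxyphenyl]-3,5,7-trimethoxychroman-4-ol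
Product: 20 (2R,3R)-6-(benzyloxy)-2-[2,3-bis(benzyloxy)-4-methoxyphenyl]-3,5,7-trimethoxychroman-4-one
Conditions: activated MnO2, CH2Cl2, rt
Reagents that add atoms: none
Why: MnO2 oxidation of an electron-rich benzylic alcohol under neutral heterogeneous conditions, which should avoid enolisation of the new alpha-methoxy ketone and retro-oxa-Michael opening. Both C4 epimers converge on one ketone.

Step 11
Reactants: 20 (2R,3R)-6-(benzyloxy)-2-[2,3-bis(benzyloxy)-4-methoxyphenyl]-3,5,7-trimethoxychroman-4-one
Product: 22 (2R,3R)-6-(benzyloxy)-2-[2,3-bis(benzyloxy)-4-methoxyphenyl]-5-hydroxy-3,7-dimethoxychroman-4-one, via dichloroboron chelate 21 (not isolated)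
Conditions: BCl3 (1.2 equiv), CH2Cl2, −78 → −20 °C; then aq. NaHCO3
Reagents that add atoms: none
Why: Chelation-controlled ether cleavage; BCl3 binds the C4 carbonyl and the peri 5-methoxy oxygen, and chloride removes the methyl group to give chelate 21, hydrolysed on work-up. Ethers without a neighbouring carbonyl should react much more slowly at this temperature.

Step 12
Reactants: 22 (2R,3R)-6-(benzyloxy)-2-[2,3-bis(benzyloxy)-4-methoxyphenyl]-5-hydroxy-3,7-dimethoxychroman-4-one
Product: 23 (2R,3R)-2-(2,3-dihydroxy-4-methoxyphenyl)-5,6-dihydroxy-3,7-dimethoxychroman-4-one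
Conditions: H2 (1 atm), palladium on carbon (10% Pd/C), EtOAc/MeOH, rt; work-up under argon
Reagents that add atoms: none
Why: Hydrogenolysis of the three aryl benzyl ethers. The methyl ethers and the hydrogen-bonded ketone should not react at one atmosphere and room temperature, and the neutral medium does not touch C2 or C3.

## Compound list

1 | syringaldehyde (4-hydroxy-3,5-dimethoxybenzaldehyde) | COc1cc(C=O)cc(OC)c1O | starting material
2 | 4-(benzyloxy)-3,5-dimethoxybenzaldehyde | COc1cc(C=O)cc(OC)c1OCc1ccccc1 | intermediate
3 | 4-(benzyloxy)-3,5-dimethoxyphenyl formate (not isolated) | COc1cc(OC=O)cc(OC)c1OCc1ccccc1 | intermediate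
4 | 4-(benzyloxy)-3,5-dimethoxyphenol | COc1cc(O)cc(OC)c1OCc1ccccc1 | intermediate
5 | 4-(benzyloxy)-2-(hydroxymethyl)-3,5-dimethoxyphenol (not isolated) | COc1cc(O)c(CO)c(OC)c1OCc1ccccc1 | intermediate
6 | 3-(benzyloxy)-6-hydroxy-2,4-dimethoxybenzaldehyde | COc1cc(O)c(C=O)c(OC)c1OCc1ccccc1 | intermediate
7 | 2,3-dihydroxy-4-methoxybenzaldehyde | COc1ccc(C=O)c(O)c1O | starting material
8 | 2,3-bis(benzyloxy)-4-methoxybenzaldehyde | COc1ccc(C=O)c(OCc2ccccc2)c1OCc1ccccc1 | intermediate
9 | bis[(pinacolato)boryl]methane | CC1(C)OB(CB2OC(C)(C)C(C)(C)O2)OC1(C)C | starting material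
10 | lithium 1-[2,3-bis(benzyloxy)-4-methoxyphenyl]-2,2-bis(4,4,5,5-tetramethyl-1,3,2-dioxaborolan-2-yl)ethan-1-olate (not isolated) | [Li+].[O-]C(c1ccc(OC)c(OCc2ccccc2)c1OCc1ccccc1)C(B1OC(C)(C)C(C)(C)O1)B1OC(C)(C)C(C)(C)O1 | intermediate
11 | (E)-2-{2-[2,3-bis(benzyloxy)-4-methoxyphenyl]ethenyl}-4,4,5,5-tetramethyl-1,3,2-dioxaborolane | COc1ccc(/C=C/B2OC(C)(C)C(C)(C)O2)c(OCc2ccccc2)c1OCc1ccccc1 | intermediate
12 | trimethyl orthoformate | COC(OC)OC | starting material
13 | 4-(benzyloxy)-2-(dimethoxymethyl)-3,5-dimethoxyphenol (not isolated) | COC(OC)c1c(O)cc(OC)c(OCc2ccccc2)c1OC | intermediate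
14 | 4-(benzyloxy)-3,5-dimethoxy-6-(methoxymethylidene)cyclohexa-2,4-dien-1-one (not isolated) | COC=C1C(=O)C=C(OC)C(OCc2ccccc2)=C1OC | intermediate
15 | (2S,3S)-6-(benzyloxy)-2-[2,3-bis(benzyloxy)-4-methoxyphenyl]-4,5,7-trimethoxy-3-(4,4,5,5-tetramethyl-1,3,2-dioxaborolan-2-yl)chromane, 2,3-trans, C4 epimers | COc1ccc([C@H]2Oc3cc(OC)c(OCc4ccccc4)c(OC)c3C(OC)[C@@H]2B5OC(C)(C)C(C)(C)O5)c(OCc2ccccc2)c1OCc1ccccc1 | intermediate
16 | (2R,3S)-6-(benzyloxy)-2-[2,3-bis(benzyloxy)-4-methoxyphenyl]-4,5,7-trimethoxy-3-[(4,4,5,5-tetramethyl-1,3,2-dioxaborolan-2-yl)oxy]chromane (not isolated) | COc1ccc([C@H]2Oc3cc(OC)c(OCc4ccccc4)c(OC)c3C(OC)[C@@H]2OB5OC(C)(C)C(C)(C)O5)c(OCc2ccccc2)c1OCc1ccccc1 | intermediate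
17 | (2R,3S)-6-(benzyloxy)-2-[2,3-bis(benzyloxy)-4-methoxyphenyl]-4,5,7-trimethoxychroman-3-ol, C4 epimers | COc1ccc([C@H]2Oc3cc(OC)c(OCc4ccccc4)c(OC)c3C(OC)[C@@H]2O)c(OCc2ccccc2)c1OCc1ccccc1 | intermediate
18 | (2R,3S)-6-(benzyloxy)-2-[2,3-bis(benzyloxy)-4-methoxyphenyl]-3,4,5,7-tetramethoxychromane, C4 epimers | COc1ccc([C@H]2Oc3cc(OC)c(OCc4ccccc4)c(OC)c3C(OC)[C@@H]2OC)c(OCc2ccccc2)c1OCc1ccccc1 | intermediate
19 | (2R,3S)-6-(benzyloxy)-2-[2,3-bis(benzyloxy)-4-methoxyphenyl]-3,5,7-trimethoxychroman-4-ol, C4 epimers | COc1ccc([C@H]2Oc3cc(OC)c(OCc4ccccc4)c(OC)c3C(O)[C@@H]2OC)c(OCc2ccccc2)c1OCc1ccccc1 | intermediate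
20 | (2R,3R)-6-(benzyloxy)-2-[2,3-bis(benzyloxy)-4-methoxyphenyl]-3,5,7-trimethoxychroman-4-one | COc1ccc([C@H]2Oc3cc(OC)c(OCc4ccccc4)c(OC)c3C(=O)[C@@H]2OC)c(OCc2ccccc2)c1OCc1ccccc1 | intermediate
21 | (2R,3R)-6-(benzyloxy)-2-[2,3-bis(benzyloxy)-4-methoxyphenyl]-5-[(dichloroboranyl)oxy]-3,7-dimethoxychroman-4-one (not isolated) | COc1ccc([C@H]2Oc3cc(OC)c(OCc4ccccc4)c(OB(Cl)Cl)c3C(=O)[C@@H]2OC)c(OCc2ccccc2)c1OCc1ccccc1 | intermediate
22 | (2R,3R)-6-(benzyloxy)-2-[2,3-bis(benzyloxy)-4-methoxyphenyl]-5-hydroxy-3,7-dimethoxychroman-4-one | COc1ccc([C@H]2Oc3cc(OC)c(OCc4ccccc4)c(O)c3C(=O)[C@@H]2OC)c(OCc2ccccc2)c1OCc1ccccc1 | intermediate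
23 | (2R,3R)-2-(2,3-dihydroxy-4-methoxyphenyl)-5,6-dihydroxy-3,7-dimethoxychroman-4-one | COc1ccc([C@H]2Oc3cc(OC)c(O)c(O)c3C(=O)[C@@H]2OC)c(O)c1O | target

## Step count and risks

Total step count: 12. Longest linear sequence: 10 steps (steps 1–3 and 6–12). The ring B branch (steps 4 and 5) joins at step 6.

**Step 6 (key step).**
- What may go wrong: poor discrimination between the two alkene faces, if either the face of the oxadiene or the endo/exo mode is not held by the phosphate, which would lower the enantiomeric purity at C2 and C3. Loss of boron by elimination if the C4 ether re-ionises in the adduct, or ipso-substitution at boron instead of ring closure. A slow addition, because the electrophilic carbon is flanked by two ortho substituents and the nucleophilic carbon bears the boronate, which would let Friedel–Crafts attack on ring B compete.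
- Fallback (known chemistry, from 4 and 8, returning at 20): phenol 4 is acetylated ortho to the hydroxyl (Ac2O, BF3·OEt2, Friedel–Crafts/Fries) to 1-[3-(benzyloxy)-6-hydroxy-2,4-dimethoxyphenyl]ethan-1-one F1, and the phenol is protected (MOMCl, NaH) as the methoxymethyl ether 1-[3-(benzyloxy)-2,4-dimethoxy-6-(methoxymethoxy)phenyl]ethan-1-one F2. Claisen–Schmidt condensation of this ketone with aldehyde 8 (KOH, EtOH) gives the (E)-chalcone F3. Juliá–Colonna epoxidation (poly-L-leucine, urea–H2O2, DBU, THF) gives the (2R,3S)-epoxy ketone F4. Methanolic HCl removes the methoxymethyl group, and the freed phenol opens the epoxide at the benzylic carbon with inversion to give the trans-dihydroflavonol (2R,3R)-6-(benzyloxy)-2-[2,3-bis(benzyloxy)-4-methoxyphenyl]-3-hydroxy-5,7-dimethoxychroman-4-one F5. Purdie methylation (MeI, Ag2O) of its 3-hydroxyl gives 20, and the route continues with step 11.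

**Step 7.**
- What may go wrong: beta-elimination from the boron ate complex. In the diequatorial conformer the C3–B bond is antiperiplanar to the ring C2–O1 bond, so ring C may open with loss of the phenoxide, or the 4-methoxy group may be expelled, before the 1,2-shift occurs.
- Fallback (from 15, returning at 18): the elimination is made the intended reaction. BF3·OEt2 in CH2Cl2 at −78 °C removes the 4-methoxy group and boron in a Peterson-type elimination to give (2S)-6-(benzyloxy)-2-[2,3-bis(benzyloxy)-4-methoxyphenyl]-5,7-dimethoxy-2H-chromene F6, in which C2 is untouched; it is kept cold and used at once. Dihydroxylation (OsO4 cat., NMO) anti to the 2-aryl group gives the 2,3-trans-3,4-cis diol (2R,3S,4S)-6-(benzyloxy)-2-[2,3-bis(benzyloxy)-4-methoxyphenyl]-5,7-dimethoxychromane-3,4-diol F7. Double O-methylation (NaH, MeI) gives 18 as its 3,4-cis isomer, and the route continues with step 9.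

**Step 9.**
- What may go wrong: proton loss from C3 in the C4 cation, which would give the enol ether and, after hydrolysis, the 3-ketone, destroying C3; or incomplete exchange because the liberated methanol competes with water.
- Fallback (from 18, returning at 20): oxidative cleavage replaces hydrolysis. DDQ in wet CH2Cl2 abstracts the C4 hydride of the benzylic methyl ether, water adds to the oxocarbenium ion, and the hemiketal collapses to ketone 20 with loss of methanol. Alcohol 19 and step 10 are bypassed, and no new compound is made.

**Step 11.**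
- What may go wrong: loss of chemoselectivity. Benzyl ethers, above all the 6-benzyl ether flanked by two oxygens, may be cleaved alongside; the C3 methoxy group may be attacked through a five-membered chelate with the ketone; or the Lewis acid may open C2–O1 and allow epimerisation. Partial debenzylation alone is harmless, since step 12 removes these groups anyway.
- Fallback (from 20, returning at 23): the order is reversed. Hydrogenolysis (H2, Pd/C) gives (2R,3R)-2-(2,3-dihydroxy-4-methoxyphenyl)-6-hydroxy-3,5,7-trimethoxychroman-4-one F8, and its peri 5-methoxy group is then cleaved with AlCl3 in MeCN through the chelate with the ketone, giving 23.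

**Step 12.**
- What may go wrong: over-reduction (hydrogenolysis of the benzylic C2–O1 bond or reduction of the aryl ketone), and oxidation by air of the catechol and pyrogallol-type rings of 23 during isolation.
- Fallback (from 22, returning at 23): non-reductive debenzylation with BCl3 and pentamethylbenzene as cation scavenger in CH2Cl2 at −78 °C gives 23 directly; no new compound is made.

## Further compounds

F1 | step 6 | 1-[3-(benzyloxy)-6-hydroxy-2,4-dimethoxyphenyl]ethan-1-one | COc1cc(O)c(C(C)=O)c(OC)c1OCc1ccccc1
F2 | step 6 | 1-[3-(benzyloxy)-2,4-dimethoxy-6-(methoxymethoxy)phenyl]ethan-1-one | COCOc1cc(OC)c(OCc2ccccc2)c(OC)c1C(C)=O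
F3 | step 6 | (E)-1-[3-(benzyloxy)-2,4-dimethoxy-6-(methoxymethoxy)phenyl]-3-[2,3-bis(benzyloxy)-4-methoxyphenyl]prop-2-en-1-one | COCOc1cc(OC)c(OCc2ccccc2)c(OC)c1C(=O)/C=C/c1ccc(OC)c(OCc2ccccc2)c1OCc1ccccc1
F4 | step 6 | [(2R,3S)-3-[2,3-bis(benzyloxy)-4-methoxyphenyl]oxiran-2-yl][3-(benzyloxy)-2,4-dimethoxy-6-(methoxymethoxy)phenyl]methanone | COCOc1cc(OC)c(OCc2ccccc2)c(OC)c1C(=O)[C@@H]1O[C@H]1c1ccc(OC)c(OCc2ccccc2)c1OCc1ccccc1
F5 | step 6 | (2R,3R)-6-(benzyloxy)-2-[2,3-bis(benzyloxy)-4-methoxyphenyl]-3-hydroxy-5,7-dimethoxychroman-4-one | COc1ccc([C@H]2Oc3cc(OC)c(OCc4ccccc4)c(OC)c3C(=O)[C@@H]2O)c(OCc2ccccc2)c1OCc1ccccc1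
F6 | step 7 | (2S)-6-(benzyloxy)-2-[2,3-bis(benzyloxy)-4-methoxyphenyl]-5,7-dimethoxy-2H-chromene | COc1ccc([C@H]2Oc3cc(OC)c(OCc4ccccc4)c(OC)c3C=C2)c(OCc2ccccc2)c1OCc1ccccc1
F7 | step 7 | (2R,3S,4S)-6-(benzyloxy)-2-[2,3-bis(benzyloxy)-4-methoxyphenyl]-5,7-dimethoxychromane-3,4-diol | COc1ccc([C@H]2Oc3cc(OC)c(OCc4ccccc4)c(OC)c3[C@H](O)[C@@H]2O)c(OCc2ccccc2)c1OCc1ccccc1
F0 | step 9 | none | none
F8 | step 11 | (2R,3R)-2-(2,3-dihydroxy-4-methoxyphenyl)-6-hydroxy-3,5,7-trimethoxychroman-4-one | COc1ccc([C@H]2Oc3cc(OC)c(O)c(OC)c3C(=O)[C@@H]2OC)c(O)c1O
F0 | step 12 | none | none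
A1 | alternative 1 | (3R)-3-{4-(benzyloxy)-2-[(ethylsulfanyl)carbonyl]-3,5-dimethoxyphenoxy}-3-[2,3-bis(benzyloxy)-4-methoxyphenyl]-2-methoxypropanoic acid | CCSC(=O)c1c(O[C@H](c2ccc(OC)c(OCc3ccccc3)c2OCc2ccccc2)C(OC)C(O)=O)cc(OC)c(OCc2ccccc2)c1OC
A2 | alternative 1 | (2R,3R)-6-(benzyloxy)-2-[2,3-bis(benzyloxy)-4-methoxyphenyl]-3,5,7-trimethoxychroman-4-one | COc1ccc([C@H]2Oc3cc(OC)c(OCc4ccccc4)c(OC)c3C(=O)[C@@H]2OC)c(OCc2ccccc2)c1OCc1ccccc1
A3 | alternative 2 | (2R,3R)-3-[2,3-bis(benzyloxy)-4-methoxyphenyl]-1-(2,3-dihydroxy-4-methoxyphenyl)-3-hydroxy-2-methoxypropan-1-one | COc1ccc(C(=O)[C@H](OC)[C@H](O)c2ccc(OC)c(OCc3ccccc3)c2OCc2ccccc2)c(O)c1O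
A4 | alternative 2 | (2R,3R)-2-[2,3-bis(benzyloxy)-4-methoxyphenyl]-5,6-dihydroxy-3,7-dimethoxychroman-4-one | COc1ccc([C@H]2Oc3cc(OC)c(O)c(O)c3C(=O)[C@@H]2OC)c(OCc2ccccc2)c1OCc1ccccc1
A5 | alternative 3 | (2R,3R)-2-[2,3-bis(benzyloxy)-4-methoxyphenyl]-5-bromo-3-methoxy-2,3-dihydro-4H-pyran-4-one | COc1ccc([C@H]2OC=C(Br)C(=O)[C@@H]2OC)c(OCc2ccccc2)c1OCc1ccccc1
A6 | alternative 3 | {[2-(benzyloxy)-1,3-dimethoxybuta-1,3-dien-1-yl]oxy}trimethylsilane | COC(=C)C(OCc1ccccc1)=C(OC)O[Si](C)(C)C
A7 | alternative 3 | (2R,3R)-6-(benzyloxy)-2-[2,3-bis(benzyloxy)-4-methoxyphenyl]-5-hydroxy-3,7-dimethoxychroman-4-one | COc1ccc([C@H]2Oc3cc(OC)c(OCc4ccccc4)c(O)c3C(=O)[C@@H]2OC)c(OCc2ccccc2)c1OCc1ccccc1
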